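## The problem

The target **32** consists of two 7-hydroxychromans (upper: ring A, with ring B on C3; lower: ring A') that share the central benzene ring E. Ring E is the 3-aryl group of the lower chroman (E6–C3') and the 4-aryl group of the upper one (E1–C4), and it also carries OMe at E2 and OH at E4. The two carbon substituents are therefore ortho to each other, and E1 is wedged between the methoxy group and the lower chroman. In a 3,5-dioxygenated ring E precursor the positions E1, E3 and E5 are all activated, so the E1 carbon cannot be placed late by electrophilic substitution with any confidence. There are three stereocentres: C3 and C4 are neighbours (3R,4S, aryl groups trans), and C3' (R) lies on the far side of ring E. C4 is a diarylmethine that cannot be epimerised under mild conditions, whereas C3 can be equilibrated to trans while C2 is a carbonyl carbon; C3' is too remote to control or be controlled by the upper pair and needs a reagent of its own. The five phenols, one pair forming a catechol in ring B, make the free compound sensitive to air and base, and the protected intermediates can undergo acid-promoted Friedel–Crafts reactions at the cation-stabilising C4; one robust protecting group, removed under neutral conditions at the end, is called for. The enabling feature is the C3' methine: it carries ring E, the C4' methylene bonded to ring A', and the C2' methylene, so it is a two-carbon unit flanked by one aryl group that can come as a nucleophile and one that can come as an electrophile, with the third substituent replaceable by boron.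

## Retrosynthesis

**Deprotection.** Target **32** is traced to its pentabenzyl ether **31** by cutting five O–benzyl bonds. Benzyl is chosen over silyl or acetal groups because it survives organolithium reagents, hydride, base and mild acid, and leaves under neutral hydrogenolysis, so the free catechol never sees base. The forward step must spare the C4 diarylmethine and the aryl–oxygen bonds of both pyrans.

**Upper pyran, O1–C2.** Chroman **31** is opened at O1–C2 to diol **30** (ring A phenol plus primary alcohol), which comes from dihydrocoumarin **29** by hydride reduction. Cutting here rather than at O1–C8a makes C2 a carbonyl carbon one stage earlier, and that is what makes C3 correctable. The forward steps are a lactone reduction that must outrun enolisation and a Mitsunobu closure.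

**C3–C4 and the acyl C–O bond.** Lactone **29** is divided into the ortho-quinone methide **28**, released from sulfone **21**, and the ring B acid **26**, activated as anhydride **27**. This is preferred to a cut at C4–C4a or E1–C4 at this stage because both upper stereocentres arise in one bond-forming event, ring B enters as a simple arylacetic acid, and the product is a lactone in which C3 can be equilibrated. The forward reaction must reach a crowded methide carbon and must override any bias from C3' through the chiral isothiourea.

**C4–C4a.** Sulfone **21** is the storable form of benzhydrol **20**, which is cut between C4 and ring A into aldehyde **16** and bromophenol **18** (used as the dilithio species **19**). The reverse polarity (a metal at E1 and a ring A aldehyde) would need a halogen at E1 of the finished lower isoflavan. Bromination of that compound cannot be expected to choose E1 over E5, E3 or the activated positions of ring A'. The C4 carbon is therefore carried on ring E from the start as a masked formyl group.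

**Lower pyran, O1'–C8a'.** Aldehyde **16** comes from dioxolane **15**, and **15** from chloro alcohol **14** by intramolecular aryl etherification. The more usual cut at C2'–O1' (phenol plus alcohol, Mitsunobu) would need a protected ring A' phenol. The acid that frees it would also open the dioxolane and let the C2' alcohol form a lactol with the E1 aldehyde. A chlorine at C8a' needs no protecting group and is inert in the steps before.

**C2'.** Alcohol **14** is traced through the homologated boronic ester **13** to the secondary boronic ester **12**. Removing one carbon turns the 2-aryl-3-arylpropanol into a 1,2-diarylethyl boronate. The forward step is a one-carbon insertion into the C–B bond followed by oxidation, both with retention.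

**E6–C3' and C4'–C4a' (key cut).** Boronic ester **12** is divided into three pieces: ring E bromide **6** (as aryllithium **10**), vinylboronic ester **9** and ring A' bromide **8**, joined through boronate **11**. Compared with enolate benzylation of a ring E arylacetic acid derivative, this cut needs no auxiliary and creates the two skeletal bonds and C3' in one operation. The forward reaction needs a catalyst that selects one alkene face and an ortho-substituted aryl group that migrates from boron to carbon.

**Building blocks.** Bromide **6** comes from aldehyde **5** by acetalisation, **5** from silyl ether **4** by exchange of silyl for benzyl, and **4** from **2** by metalation (via **3**) and formylation between bromine and methoxy; **2** is the silyl ether of commercial phenol **1**. The bulky silyl group is there only to close off E3 and E5 during the metalation. Bromide **8** is the benzyl ether of **7**, bromophenol **18** the monobenzyl ether of **17**, and acid **26** comes from aldehyde **22** by benzylation (**23**), methoxymethylenation (**24**) and hydrolysis–oxidation (via **25**).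

## Roads not taken

**Alternative 1:** The cut is C4–C4a, made last in the upper ring. Carbinol A1 carries ring B at C3, a 3-benzyloxyphenyl ether on C2 and a free hydroxyl at E4. Acid would dehydrate A1 to the para-quinone methide of ring E (E4 is para to E1), and the tethered arene would attack C4 through the carbon para to its benzyloxy group, closing the pyran to give A2.
- Merits: the closure is intramolecular and six-membered, so crowding at C4 counts for less than in a bimolecular addition, and C4 is set by C3 through a chair-like transition state with both aryl groups equatorial (trans).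
- Weak points: C3 must be made beforehand on an open chain next to an ionisable carbinol, where a 1,2-shift of the electron-rich ring B through a phenonium ion is a real danger. E4 must be told apart from four other phenols, so the uniform benzyl scheme is lost. The arene can also attack ortho to both of its oxygens. The plan is silent on C3' and on how the E1 carbon is placed.
- Comparison: for the C4 centre itself this road is probably the safer one, and the chosen plan has nothing of equal quality at step 16. The chosen plan sets against it a single catalytic event for C3 and C4 with C3 correctable in the lactone, one protecting group throughout, and ring B introduced as an acid in the last C–C bond formation. If step 16 failed on steric grounds, this closure would be the first idea to borrow.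

**Alternative 2:** The cut is C3–C4 together with the acyl O1–C2 bond. Base frees the ortho-quinone methide from sulfone A3, the isothiourea-bound enolate derived from acid **26** adds to the methide carbon, and the phenoxide closes the lactone to give A4 with all three stereocentres.
- Merits: convergent; both upper centres and the ring form in one step; C3 is correctable.
- Weak points: the methide carbon is flanked by both ortho substituents of ring E, and the catalyst must overrule C3'.
- Comparison: the chosen plan uses this annulation unchanged as step 16 (A3 is **21**, A4 is **29**), so in the upper half the two roads are equal and share the risk. They differ in what organises the plan. With the annulation at the centre, the lower isoflavan inside A3 is an unsolved input, and the usual isoflavan routes neither place a carbon at E1 nor deliver a 3,5-dioxygenated 3-aryl ring cheaply. The conjunctive coupling answers exactly that question and sets C3' while doing so.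

**Alternative 3:** The cut removes both carbon arms of ring E at once (E6–C3' and E1–C4). The aryne from silyl triflate A5 would insert into the bond between the alpha carbon and the ketone of beta-keto ester A6: the enolate carbon adds meta to the methoxy group (E6), the aryl anion at E1 attacks the ketone, and the cyclobutoxide fragments to keto ester A7.
- Merits: the ortho relationship of the two arms and its orientation to the methoxy group follow from the known regiochemistry of 3-alkoxyarynes in one step. This is shorter and arguably more secure than the four steps, one a directed metalation, that the chosen plan spends on **6**.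
- Weak points: A7 has no stereocentre. C3' would have to be set afterwards by asymmetric benzylation of a hindered ortho-acyl arylacetate. C4 arrives as a diaryl ketone, from which C3, ring B and the pyran oxygen bridge must still be built, and C4 would finally be set at a tetrasubstituted alkene or a doubly ortho-flanked ketone. A5 itself needs a regiodefined tetrasubstituted arene, so part of the regiochemical problem returns.
- Comparison: better economy in assembling ring E, weaker in every stereochemical respect. The chosen plan pays more steps for ring E but obtains C3' together with the carbon skeleton.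

Key step: step 6

## Route

Assumption: the enantiomer named for the ferrocenyl bisphosphine (step 6) is the one expected, by analogy with simple substrates, to give the configuration drawn; if a model reaction shows the opposite sense, the equally available mirror-image catalyst is used. For the isothiourea (step 16), whose enantiomers are equally available, the sense of induction is to be established in a model reaction.

Step 1
Reactants: 1 3-bromo-5-methoxyphenol
Product: 2 (3-bromo-5-methoxyphenoxy)tri(propan-2-yl)silane
Conditions: TIPSCl, imidazole, DMF, rt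
Reagents that add atoms: chlorotri(propan-2-yl)silane, CC(C)[Si](Cl)(C(C)C)C(C)C
Why: Imidazole-promoted silylation of a phenol; the bulky triisopropylsilyl ether neither directs metalation nor leaves room for it at its ortho positions, which is what step 2 needs.

Step 2
Reactants: 2 (3-bromo-5-methoxyphenoxy)tri(propan-2-yl)silane
Product: 4 2-bromo-6-methoxy-4-(triisopropylsilyloxy)benzaldehyde, via aryllithium 3 (not isolated)
Conditions: LiN(i-Pr)2 (1.15 equiv), THF, −78 °C; DMF, −78 → 0 °C; aq. NH4Cl
Reagents that add atoms: N,N-dimethylformamide, CN(C)C=O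
Why: Directed ortho metalation: the amide base removes the proton flanked by bromine and methoxy (E1), the most acidic site and the only one not shielded by the silyl ether, at a temperature where the ortho-bromoaryllithium does not lose LiBr; formylation then places the future C4 carbon regiospecifically.

Step 3
Reactants: 4 2-bromo-6-methoxy-4-(triisopropylsilyloxy)benzaldehyde
Product: 5 4-(benzyloxy)-2-bromo-6-methoxybenzaldehyde
Conditions: CsF, BnBr, DMF, rt
Reagents that add atoms: benzyl bromide, BrCc1ccccc1
Why: Fluoride cleaves the aryl silyl ether (the phenoxide para to the formyl group is a good leaving group) and the caesium phenoxide is benzylated in the same pot (Williamson ether synthesis), so that every phenol carries the same protecting group from here on.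

Step 4
Reactants: 5 4-(benzyloxy)-2-bromo-6-methoxybenzaldehyde
Product: 6 2-[4-(benzyloxy)-2-bromo-6-methoxyphenyl]-1,3-dioxolane
Conditions: HOCH2CH2OH, p-TsOH·H2O (cat.), toluene, reflux, Dean–Stark
Reagents that add atoms: ethane-1,2-diol, OCCO
Why: Acid-catalysed acetalisation with azeotropic removal of water; the dioxolane masks the aldehyde against the organolithium chemistry of steps 6 and 7 and is the most compact acetal that can sit next to the migrating carbon.

Step 5
Reactants: 7 4-bromo-3-chlorophenol
Product: 8 4-(benzyloxy)-1-bromo-2-chlorobenzene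
Conditions: BnBr, K2CO3, DMF, rt
Reagents that add atoms: benzyl bromide, BrCc1ccccc1
Why: Williamson ether synthesis on a single phenol; the chlorine ortho to bromine is the later attachment point of O1'.

Step 6
Reactants: 6 2-[4-(benzyloxy)-2-bromo-6-methoxyphenyl]-1,3-dioxolane; 9 vinylboronic acid pinacol ester; 8 4-(benzyloxy)-1-bromo-2-chlorobenzene
Product: 12 (R)-1-(ring E aryl)-2-(ring A' aryl)ethyl pinacol boronic ester, via aryllithium 10 (not isolated), via lithium vinylboronate complex 11 (not isolated)
Conditions: 6, t-BuLi (2.0 equiv), Et2O, −78 °C; 9, −78 °C → rt; solvent exchange to THF; 8, Pd(OAc)2 (2 mol%), (R,R)-(Sp,Sp)-MandyPhos [1,1'-bis{bis(4-methoxy-3,5-dimethylphenyl)phosphino}-2,2'-bis{(R)-(dimethylamino)(phenyl)methyl}ferrocene] (2.4 mol%), NaOTf (2 equiv), THF, 60 °C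
Reagents that add atoms: none
Why: Bromine–lithium exchange of 6 gives aryllithium 10, which adds to the vacant orbital on boron of 9 to give the tetracoordinate boronate 11. Pd(OAc)2 and the ferrocenyl bisphosphine give a zerovalent palladium complex that inserts into the C–Br bond of 8, and NaOTf takes up bromide so that a cationic divalent arylpalladium species can bind the vinyl group of 11. Coordination triggers a 1,2-metallate shift in which ring E moves from boron to the inner vinyl carbon anti to palladium (bond E6–C3'), and reductive elimination from the resulting alkyl(aryl)palladium joins the terminal carbon to ring A' (bond C4'–C4a'). The closest known reaction type is the palladium-catalysed enantioselective conjunctive cross-coupling of vinylboron ate complexes with aryl electrophiles, which covers ortho-substituted migrating aryl groups and aryl bromides in the presence of triflate salts. No ring is closed. The one new stereocentre, C3', is set by the chiral ligand, which selects the alkene face that binds palladium; the migration is then stereospecifically anti. The step needs aryl migration rather than migration of a pinacol oxygen (secured by the higher migratory aptitude of the sp2 carbon), the conjunctive path rather than direct aryl transfer to palladium (secured by the chelating bisphosphine on a cationic metal), and insertion into C–Br rather than C–Cl (secured by bond strength).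

Step 7
Reactants: 12 (R)-1-(ring E aryl)-2-(ring A' aryl)ethyl pinacol boronic ester
Product: 14 (2R)-2-[5-(benzyloxy)-2-(1,3-dioxolan-2-yl)-3-methoxyphenyl]-3-[4-(benzyloxy)-2-chlorophenyl]propan-1-ol, via homologated boronic ester 13 (not isolated)
Conditions: BrCH2Cl (3 equiv), n-BuLi (2.5 equiv), THF, −78 °C → rt; then NaOH (3 M), H2O2 (30%), 0 °C → rt
Reagents that add atoms: bromochloromethane, ClCBr; hydrogen peroxide, OO
Why: Matteson homologation: chloromethyllithium formed in situ adds to boron and the benzylic carbon migrates with retention, displacing chloride; oxidation of the new primary C–B bond with alkaline peroxide also goes with retention, so C3' keeps its configuration and gains the C2' hydroxymethyl group.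

Step 8
Reactants: 14 (2R)-2-[5-(benzyloxy)-2-(1,3-dioxolan-2-yl)-3-methoxyphenyl]-3-[4-(benzyloxy)-2-chlorophenyl]propan-1-ol
Product: 15 (3R)-7-(benzyloxy)-3-[5-(benzyloxy)-2-(1,3-dioxolan-2-yl)-3-methoxyphenyl]chroman
Conditions: Pd(OAc)2 (3 mol%), 2-(di-tert-butylphosphino)-1,1'-binaphthyl (4 mol%), Cs2CO3, toluene, 80 °C
Reagents that add atoms: none
Why: Palladium-catalysed intramolecular aryl etherification (Buchwald–Hartwig type) of a primary alcohol with an aryl chloride; the bulky electron-rich phosphine favours C–O reductive elimination over beta-hydride elimination, the six-membered ring forms at O1'–C8a', and C3' is not involved.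

Step 9
Reactants: 15 (3R)-7-(benzyloxy)-3-[5-(benzyloxy)-2-(1,3-dioxolan-2-yl)-3-methoxyphenyl]chroman
Product: 16 4-(benzyloxy)-2-[(3R)-7-(benzyloxy)chroman-3-yl]-6-methoxybenzaldehyde
Conditions: HCl (1 M), THF, rt
Reagents that add atoms: water, O
Why: Mild acid hydrolysis of an acetal of an electron-rich benzaldehyde; the benzyl ethers, the chroman and the non-enolisable C3' centre are untouched.

Step 10
Reactants: 17 4-bromobenzene-1,3-diol
Product: 18 5-(benzyloxy)-2-bromophenol
Conditions: BnBr (1.0 equiv), K2CO3, acetone, rt
Reagents that add atoms: benzyl bromide, BrCc1ccccc1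
Why: Williamson ether synthesis; the hydroxyl para to bromine is the less hindered one and should react preferentially with one equivalent of benzyl bromide, the regioisomer and the dibenzyl ether being removed by chromatography.

Step 11
Reactants: 18 5-(benzyloxy)-2-bromophenol; 16 4-(benzyloxy)-2-[(3R)-7-(benzyloxy)chroman-3-yl]-6-methoxybenzaldehyde
Product: 20 ortho-hydroxybenzhydrol joining ring A to C4 on ring E (both carbinol epimers), via dilithiated phenol 19 (not isolated)
Conditions: 18, n-BuLi (2.2 equiv), THF, −78 → 0 °C; 16, −78 → 0 °C; aq. NH4Cl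
Reagents that add atoms: none
Why: The first equivalent of n-BuLi deprotonates the phenol and the second exchanges the bromine; the ortho-lithiophenoxide adds to the aldehyde (1,2-addition of an aryllithium) and gives the benzhydrol without a phenol protecting group; the carbinol configuration is irrelevant because this carbon becomes trigonal in step 16.

Step 12
Reactants: 20 ortho-hydroxybenzhydrol joining ring A to C4 on ring E
Product: 21 ortho-hydroxybenzhydryl 4-tolyl sulfone (both epimers)
Conditions: p-TolSO2Na (3 equiv), HCO2H, THF/H2O, rt
Reagents that add atoms: sodium 4-methylbenzenesulfinate, [Na+].[O-]S(=O)c1ccc(C)cc1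
Why: Acid ionises the doubly donor-stabilised benzhydrol and the sulfinate captures the cation at sulfur, giving a storable sulfone that releases the ortho-quinone methide again under mild base (a standard quinone methide precursor).

Step 13
Reactants: 22 2,3-dihydroxy-4-methoxybenzaldehyde
Product: 23 2,3-bis(benzyloxy)-4-methoxybenzaldehyde
Conditions: BnBr (2.4 equiv), K2CO3, DMF, 50 °C
Reagents that add atoms: benzyl bromide, BrCc1ccccc1
Why: Double Williamson ether synthesis; protecting the catechol at the outset removes its sensitivity to oxidation.

Step 14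
Reactants: 23 2,3-bis(benzyloxy)-4-methoxybenzaldehyde
Product: 24 2,3-bis(benzyloxy)-4-methoxy-1-(2-methoxyethenyl)benzene (E/Z mixture)
Conditions: Ph3P(CH2OMe)Cl, KOt-Bu, THF, 0 °C → rt
Reagents that add atoms: (methoxymethyl)triphenylphosphonium chloride, [Cl-].COC[P+](c1ccccc1)(c1ccccc1)c1ccccc1
Why: Wittig methoxymethylenation adds the one carbon that becomes C2; the alkene geometry is irrelevant because both isomers hydrolyse to the same aldehyde.

Step 15
Reactants: 24 2,3-bis(benzyloxy)-4-methoxy-1-(2-methoxyethenyl)benzene
Product: 26 2-[2,3-bis(benzyloxy)-4-methoxyphenyl]acetic acid, via arylacetaldehyde 25 (not isolated)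
Conditions: HCl (2 M), THF, rt; then NaH2PO4, 2-methylbut-2-ene, NaClO2, t-BuOH/H2O, 0 °C → rt
Reagents that add atoms: water, O; sodium chlorite, [Na+].[O-]Cl=O
Why: Acid hydrolysis of the enol ether gives the arylacetaldehyde, which is oxidised at once (Pinnick oxidation) because such aldehydes do not store well; buffered chlorite with an alkene scavenger leaves benzyl ethers and the electron-rich ring alone.

Step 16
Reactants: 21 ortho-hydroxybenzhydryl 4-tolyl sulfone; 26 2-[2,3-bis(benzyloxy)-4-methoxyphenyl]acetic acid
Product: 29 (3R,4S)-3,4-diaryl-3,4-dihydrocoumarin (pentabenzyl ether), via mixed pivalic anhydride 27 (not isolated), via ortho-quinone methide 28 (not isolated)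
Conditions: 26, t-BuCOCl, i-Pr2NEt, CH2Cl2, 0 °C; then 21, HyperBTM (10 mol%, enantiomer chosen for the configuration of 29), Cs2CO3, 0 °C → rt; then DBU (0.2 equiv), rt
Reagents that add atoms: none
Why: Isothiourea-catalysed Michael addition–lactonisation (formal [4+2]): the catalyst is acylated by 27 and deprotonated to a (Z)-ammonium enolate, which adds to the exocyclic carbon of 28 released from the sulfone by base (C3–C4); the phenoxide then acylates (O1–C2, six-membered lactone) and frees the catalyst. The catalyst fixes the enolate face and through it the face of the quinone methide, so C4 is set by the reagent and not by the remote C3'; C3 lies alpha to the lactone carbonyl and DBU equilibrates it to the more stable trans arrangement.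

Step 17
Reactants: 29 (3R,4S)-3,4-diaryl-3,4-dihydrocoumarin (pentabenzyl ether)
Product: 30 (2R,3S)-2,3,3-triarylpropan-1-ol with free ring A phenol
Conditions: LiAlH4, THF, 0 °C
Reagents that add atoms: none
Why: Hydride reduction of an aryl ester to the primary alcohol and the phenol; hydride addition to the lactone is faster than enolisation, so C3 keeps its configuration.

Step 18
Reactants: 30 (2R,3S)-2,3,3-triarylpropan-1-ol with free ring A phenol
Product: 31 pentabenzyl ether of the target
Conditions: PPh3, DIAD, THF, 0 °C → rt
Reagents that add atoms: none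
Why: Mitsunobu etherification: the primary alcohol is activated as its oxyphosphonium ion and displaced by the only free phenoxide (six-membered ring, bond O1–C2); no stereocentre takes part.

Step 19
Reactants: 31 pentabenzyl ether of the target
Product: 32 CNP0227211.1
Conditions: H2 (1 atm), Pd/C (10%), EtOAc/MeOH, rt
Reagents that add atoms: none
Why: Hydrogenolysis of five benzyl aryl ethers under neutral conditions; the C4 diarylmethine and the aryl–oxygen and alkyl–oxygen bonds of the two pyrans are not benzylic C–O bonds and remain.

## Compound list

1 | 3-bromo-5-methoxyphenol | COc1cc(O)cc(Br)c1 | starting material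
2 | (3-bromo-5-methoxyphenoxy)tri(propan-2-yl)silane | COc1cc(Br)cc(O[Si](C(C)C)(C(C)C)C(C)C)c1 | intermediate
3 | [2-bromo-6-methoxy-4-(triisopropylsilyloxy)phenyl]lithium (formed in situ) | [Li]c1c(Br)cc(O[Si](C(C)C)(C(C)C)C(C)C)cc1OC | intermediate
4 | 2-bromo-6-methoxy-4-(triisopropylsilyloxy)benzaldehyde | O=Cc1c(Br)cc(O[Si](C(C)C)(C(C)C)C(C)C)cc1OC | intermediate
5 | 4-(benzyloxy)-2-bromo-6-methoxybenzaldehyde | O=Cc1c(Br)cc(OCc2ccccc2)cc1OC | intermediate
6 | 2-[4-(benzyloxy)-2-bromo-6-methoxyphenyl]-1,3-dioxolane | COc1cc(OCc2ccccc2)cc(Br)c1C1OCCO1 | intermediate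
7 | 4-bromo-3-chlorophenol | Oc1ccc(Br)c(Cl)c1 | starting material
8 | 4-(benzyloxy)-1-bromo-2-chlorobenzene | Clc1cc(OCc2ccccc2)ccc1Br | intermediate
9 | vinylboronic acid pinacol ester (2-ethenyl-4,4,5,5-tetramethyl-1,3,2-dioxaborolane) | C=CB1OC(C)(C)C(C)(C)O1 | starting material
10 | [5-(benzyloxy)-2-(1,3-dioxolan-2-yl)-3-methoxyphenyl]lithium (formed in situ) | [Li]c1cc(OCc2ccccc2)cc(OC)c1C1OCCO1 | intermediate
11 | lithium [5-(benzyloxy)-2-(1,3-dioxolan-2-yl)-3-methoxyphenyl](ethenyl)(pinacolato)borate (formed in situ) | [Li+].C=C[B-]1(OC(C)(C)C(C)(C)O1)c1cc(OCc2ccccc2)cc(OC)c1C1OCCO1 | intermediate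
12 | 2-[(1R)-1-[5-(benzyloxy)-2-(1,3-dioxolan-2-yl)-3-methoxyphenyl]-2-[4-(benzyloxy)-2-chlorophenyl]ethyl]-4,4,5,5-tetramethyl-1,3,2-dioxaborolane | COc1cc(OCc2ccccc2)cc([C@@H](Cc2ccc(OCc3ccccc3)cc2Cl)B2OC(C)(C)C(C)(C)O2)c1C1OCCO1 | intermediate
13 | 2-[(2R)-2-[5-(benzyloxy)-2-(1,3-dioxolan-2-yl)-3-methoxyphenyl]-3-[4-(benzyloxy)-2-chlorophenyl]propyl]-4,4,5,5-tetramethyl-1,3,2-dioxaborolane (formed in situ) | COc1cc(OCc2ccccc2)cc([C@@H](Cc2ccc(OCc3ccccc3)cc2Cl)CB2OC(C)(C)C(C)(C)O2)c1C1OCCO1 | intermediate
14 | (2R)-2-[5-(benzyloxy)-2-(1,3-dioxolan-2-yl)-3-methoxyphenyl]-3-[4-(benzyloxy)-2-chlorophenyl]propan-1-ol | COc1cc(OCc2ccccc2)cc([C@@H](Cc2ccc(OCc3ccccc3)cc2Cl)CO)c1C1OCCO1 | intermediate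
15 | (3R)-7-(benzyloxy)-3-[5-(benzyloxy)-2-(1,3-dioxolan-2-yl)-3-methoxyphenyl]-3,4-dihydro-2H-chromene | COc1cc(OCc2ccccc2)cc([C@@H]2COc3cc(OCc4ccccc4)ccc3C2)c1C1OCCO1 | intermediate
16 | 4-(benzyloxy)-2-[(3R)-7-(benzyloxy)-3,4-dihydro-2H-chromen-3-yl]-6-methoxybenzaldehyde | COc1cc(OCc2ccccc2)cc([C@@H]2COc3cc(OCc4ccccc4)ccc3C2)c1C=O | intermediate
17 | 4-bromobenzene-1,3-diol (4-bromoresorcinol) | Oc1ccc(Br)c(O)c1 | starting material
18 | 5-(benzyloxy)-2-bromophenol | Oc1cc(OCc2ccccc2)ccc1Br | intermediate
19 | lithium 5-(benzyloxy)-2-lithiophenolate (formed in situ) | [Li]Oc1cc(OCc2ccccc2)ccc1[Li] | intermediate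
20 | 5-(benzyloxy)-2-{[4-(benzyloxy)-2-[(3R)-7-(benzyloxy)-3,4-dihydro-2H-chromen-3-yl]-6-methoxyphenyl](hydroxy)methyl}phenol, both epimers at the carbinol carbon | COc1cc(OCc2ccccc2)cc([C@@H]2COc3cc(OCc4ccccc4)ccc3C2)c1C(O)c1ccc(OCc2ccccc2)cc1O | intermediate
21 | 5-(benzyloxy)-2-{[4-(benzyloxy)-2-[(3R)-7-(benzyloxy)-3,4-dihydro-2H-chromen-3-yl]-6-methoxyphenyl](4-methylbenzenesulfonyl)methyl}phenol, both epimers at the sulfonyl-bearing carbon | COc1cc(OCc2ccccc2)cc([C@@H]2COc3cc(OCc4ccccc4)ccc3C2)c1C(c1ccc(OCc2ccccc2)cc1O)S(=O)(=O)c1ccc(C)cc1 | intermediate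
22 | 2,3-dihydroxy-4-methoxybenzaldehyde | COc1ccc(C=O)c(O)c1O | starting material
23 | 2,3-bis(benzyloxy)-4-methoxybenzaldehyde | COc1ccc(C=O)c(OCc2ccccc2)c1OCc1ccccc1 | intermediate
24 | 2,3-bis(benzyloxy)-4-methoxy-1-(2-methoxyethenyl)benzene, E/Z mixture | COC=Cc1ccc(OC)c(OCc2ccccc2)c1OCc1ccccc1 | intermediate
25 | 2-[2,3-bis(benzyloxy)-4-methoxyphenyl]acetaldehyde (formed in situ) | O=CCc1ccc(OC)c(OCc2ccccc2)c1OCc1ccccc1 | intermediate
26 | 2-[2,3-bis(benzyloxy)-4-methoxyphenyl]acetic acid | OC(=O)Cc1ccc(OC)c(OCc2ccccc2)c1OCc1ccccc1 | intermediate
27 | 2-[2,3-bis(benzyloxy)-4-methoxyphenyl]acetic 2,2-dimethylpropanoic anhydride (formed in situ) | CC(C)(C)C(=O)OC(=O)Cc1ccc(OC)c(OCc2ccccc2)c1OCc1ccccc1 | intermediate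
28 | 3-(benzyloxy)-6-{[4-(benzyloxy)-2-[(3R)-7-(benzyloxy)-3,4-dihydro-2H-chromen-3-yl]-6-methoxyphenyl]methylidene}cyclohexa-2,4-dien-1-one (formed in situ) | COc1cc(OCc2ccccc2)cc([C@@H]2COc3cc(OCc4ccccc4)ccc3C2)c1C=C1C=CC(OCc2ccccc2)=CC1=O | intermediate
29 | (3R,4S)-7-(benzyloxy)-4-{4-(benzyloxy)-2-[(3R)-7-(benzyloxy)-3,4-dihydro-2H-chromen-3-yl]-6-methoxyphenyl}-3-[2,3-bis(benzyloxy)-4-methoxyphenyl]-3,4-dihydro-2H-chromen-2-one | COc1ccc([C@@H]2C(=O)Oc3cc(OCc4ccccc4)ccc3[C@H]2c2c(OC)cc(OCc3ccccc3)cc2[C@@H]2COc3cc(OCc4ccccc4)ccc3C2)c(OCc2ccccc2)c1OCc1ccccc1 | intermediate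
30 | (2R,3S)-3-[4-(benzyloxy)-2-hydroxyphenyl]-3-{4-(benzyloxy)-2-[(3R)-7-(benzyloxy)-3,4-dihydro-2H-chromen-3-yl]-6-methoxyphenyl}-2-[2,3-bis(benzyloxy)-4-methoxyphenyl]propan-1-ol | COc1ccc([C@H](CO)[C@@H](c2ccc(OCc3ccccc3)cc2O)c2c(OC)cc(OCc3ccccc3)cc2[C@@H]2COc3cc(OCc4ccccc4)ccc3C2)c(OCc2ccccc2)c1OCc1ccccc1 | intermediate
31 | (3R,4S)-7-(benzyloxy)-4-{4-(benzyloxy)-2-[(3R)-7-(benzyloxy)-3,4-dihydro-2H-chromen-3-yl]-6-methoxyphenyl}-3-[2,3-bis(benzyloxy)-4-methoxyphenyl]-3,4-dihydro-2H-chromene | COc1ccc([C@@H]2COc3cc(OCc4ccccc4)ccc3[C@H]2c2c(OC)cc(OCc3ccccc3)cc2[C@@H]2COc3cc(OCc4ccccc4)ccc3C2)c(OCc2ccccc2)c1OCc1ccccc1 | intermediate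
32 | (3R,4S)-3-(2,3-dihydroxy-4-methoxyphenyl)-4-{4-hydroxy-2-[(3R)-7-hydroxy-3,4-dihydro-2H-chromen-3-yl]-6-methoxyphenyl}-3,4-dihydro-2H-chromen-7-ol (CNP0227211.1) | COc1ccc([C@@H]2COc3cc(O)ccc3[C@H]2c2c(OC)cc(O)cc2[C@@H]2COc3cc(O)ccc3C2)c(O)c1O | target

## Step count and least certain steps

Total: 19 steps. Longest linear sequence: 14 steps (steps 1, 2, 3, 4, 6, 7, 8, 9, 11, 12, 16, 17, 18, 19).

**Step 6 (key step).**
- What may go wrong: the migrating ring E carries the dioxolane ortho to boron, which slows the 1,2-shift, and lithium bromide from the exchange can occupy the site on palladium that the alkene needs. Direct aryl transfer from boron to palladium or beta-hydride loss after migration may then compete, and a slower conjunctive path usually also means lower enantioselectivity.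
- Fallback (sets out from 6, returns at 12): the two bonds are made in separate known steps, so ring E no longer has to migrate.
 - Suzuki–Miyaura coupling of 6 with 9 (Pd(OAc)2, SPhos, K3PO4, dioxane/H2O) gives the styrene 2-[4-(benzyloxy)-2-ethenyl-6-methoxyphenyl]-1,3-dioxolane F1.
 - Enantioselective alkene diboration with B2(pin)2 (Pt(dba)3, a TADDOL-derived phosphonite, THF, 60 °C) gives the (R)-1,2-bis(pinacolboryl)ethyl arene F2.
 - Site-selective Suzuki–Miyaura coupling of the primary C–B bond of F2 with 8 (Pd(OAc)2, RuPhos, KOH, THF/H2O, 70 °C) returns 12.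

**Step 16.**
- What may go wrong: attack on the quinone methide carbon, which is shielded on both faces by the ortho substituents of the twisted ring E, may be slower than decay of the ammonium enolate. Facial selection at C4 may also be poor, since the catalyst has to override whatever bias C3' exerts.
- Fallback (sets out from 20, returns at 29): the C3–C4 bond is made intramolecularly.
 - Oxidation of 20 with MnO2 (CH2Cl2, rt) gives the 2-hydroxybenzophenone F3.
 - Perkin condensation of F3 with acid 26 (Ac2O, Et3N, 120 °C) acylates the phenol and closes by intramolecular aldol condensation to the 3,4-diarylcoumarin F4.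
 - Conjugate reduction of F4 by electron transfer (SmI2, t-BuOH, THF/N,N-dimethylacetamide) followed by DBU gives the trans-dihydrocoumarin as two diastereomers, from which 29 is separated by chromatography.
 - The price is the loss of control over C4.

**Step 8.**
- What may go wrong: beta-hydride elimination from the palladium alkoxide (oxidation of the alcohol with loss of chlorine) and slow insertion into the electron-rich, ortho-alkylated C–Cl bond.
- Fallback (sets out from 6 and 18, returns at 15): the ring is closed at C2'–O1' instead.
 - 18 is silylated (TIPSCl, imidazole, DMF) to [5-(benzyloxy)-2-bromophenoxy]tri(propan-2-yl)silane F5.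
 - F5 takes the place of 8 in the conjunctive coupling of step 6 and gives the silyloxy boronic ester F6.
 - Homologation and oxidation as in step 7 give the silyloxy alcohol F7.
 - Bu4NF (THF, 0 °C) frees the phenol diol F8.
 - Mitsunobu closure (PPh3, DIAD, THF) gives 15.

**Step 2.**
- What may go wrong: loss of LiBr from the ortho-bromoaryllithium (aryne formation) or bromine migration between ring positions if the temperature rises, and partial metalation at E5.
- Fallback (sets out from 2, returns at 4): an electrophilic route, Rieche formylation (Cl2CHOMe, TiCl4, CH2Cl2, −78 → 0 °C). TiCl4 bound to the methoxy oxygen delivers the electrophile to its free ortho position E1, which is also para to the silyl ether, while E3 and E5 stay shielded. This makes no compound outside the list (F0).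

## Further compounds

F1 | step 6 | 2-[4-(benzyloxy)-2-ethenyl-6-methoxyphenyl]-1,3-dioxolane | COc1cc(OCc2ccccc2)cc(C=C)c1C1OCCO1
F2 | step 6 | 2,2'-{(1R)-1-[5-(benzyloxy)-2-(1,3-dioxolan-2-yl)-3-methoxyphenyl]ethane-1,2-diyl}bis(4,4,5,5-tetramethyl-1,3,2-dioxaborolane) | COc1cc(OCc2ccccc2)cc([C@@H](CB2OC(C)(C)C(C)(C)O2)B2OC(C)(C)C(C)(C)O2)c1C1OCCO1
F3 | step 16 | [4-(benzyloxy)-2-hydroxyphenyl]{4-(benzyloxy)-2-[(3R)-7-(benzyloxy)-3,4-dihydro-2H-chromen-3-yl]-6-methoxyphenyl}methanone | COc1cc(OCc2ccccc2)cc([C@@H]2COc3cc(OCc4ccccc4)ccc3C2)c1C(=O)c1ccc(OCc2ccccc2)cc1O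
F4 | step 16 | 7-(benzyloxy)-4-{4-(benzyloxy)-2-[(3R)-7-(benzyloxy)-3,4-dihydro-2H-chromen-3-yl]-6-methoxyphenyl}-3-[2,3-bis(benzyloxy)-4-methoxyphenyl]-2H-chromen-2-one | COc1ccc(C2=C(c3c(OC)cc(OCc4ccccc4)cc3[C@@H]3COc4cc(OCc5ccccc5)ccc4C3)c3ccc(OCc4ccccc4)cc3OC2=O)c(OCc2ccccc2)c1OCc1ccccc1
F5 | step 8 | [5-(benzyloxy)-2-bromophenoxy]tri(propan-2-yl)silane | CC(C)[Si](Oc1cc(OCc2ccccc2)ccc1Br)(C(C)C)C(C)C
F6 | step 8 | 2-[(1R)-1-[5-(benzyloxy)-2-(1,3-dioxolan-2-yl)-3-methoxyphenyl]-2-[4-(benzyloxy)-2-(triisopropylsilyloxy)phenyl]ethyl]-4,4,5,5-tetramethyl-1,3,2-dioxaborolane | COc1cc(OCc2ccccc2)cc([C@@H](Cc2ccc(OCc3ccccc3)cc2O[Si](C(C)C)(C(C)C)C(C)C)B2OC(C)(C)C(C)(C)O2)c1C1OCCO1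
F7 | step 8 | (2R)-2-[5-(benzyloxy)-2-(1,3-dioxolan-2-yl)-3-methoxyphenyl]-3-[4-(benzyloxy)-2-(triisopropylsilyloxy)phenyl]propan-1-ol | COc1cc(OCc2ccccc2)cc([C@@H](Cc2ccc(OCc3ccccc3)cc2O[Si](C(C)C)(C(C)C)C(C)C)CO)c1C1OCCO1
F8 | step 8 | 5-(benzyloxy)-2-{(2R)-2-[5-(benzyloxy)-2-(1,3-dioxolan-2-yl)-3-methoxyphenyl]-3-hydroxypropyl}phenol | COc1cc(OCc2ccccc2)cc([C@@H](Cc2ccc(OCc3ccccc3)cc2O)CO)c1C1OCCO1
F0 | step 2 | none | none
A1 | alternative 1 | C4 carbinol with free E4 hydroxyl and a 3-benzyloxyphenyl ether on C2 (C3 and C3' as in the target, carbinol carbon unspecified) | COc1ccc([C@H](COc2cccc(OCc3ccccc3)c2)C(O)c2c(OC)cc(O)cc2[C@@H]2COc3cc(OCc4ccccc4)ccc3C2)c(OCc2ccccc2)c1OCc1ccccc1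
A2 | alternative 1 | tetrabenzyl ether of the target with the ring E phenol free | COc1ccc([C@@H]2COc3cc(OCc4ccccc4)ccc3[C@H]2c2c(OC)cc(O)cc2[C@@H]2COc3cc(OCc4ccccc4)ccc3C2)c(OCc2ccccc2)c1OCc1ccccc1
A3 | alternative 2 | ortho-hydroxybenzhydryl 4-tolyl sulfone (same structure as 21) | COc1cc(OCc2ccccc2)cc([C@@H]2COc3cc(OCc4ccccc4)ccc3C2)c1C(c1ccc(OCc2ccccc2)cc1O)S(=O)(=O)c1ccc(C)cc1
A4 | alternative 2 | trans-3,4-diaryl-3,4-dihydrocoumarin with all three stereocentres (same structure as 29) | COc1ccc([C@@H]2C(=O)Oc3cc(OCc4ccccc4)ccc3[C@H]2c2c(OC)cc(OCc3ccccc3)cc2[C@@H]2COc3cc(OCc4ccccc4)ccc3C2)c(OCc2ccccc2)c1OCc1ccccc1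
A5 | alternative 3 | 5-(benzyloxy)-3-methoxy-2-(trimethylsilyl)phenyl trifluoromethanesulfonate | COc1cc(OCc2ccccc2)cc(OS(=O)(=O)C(F)(F)F)c1[Si](C)(C)C
A6 | alternative 3 | methyl 3-[2,4-bis(benzyloxy)phenyl]-3-oxopropanoate | COC(=O)CC(=O)c1ccc(OCc2ccccc2)cc1OCc1ccccc1
A7 | alternative 3 | methyl 2-[2-(2,4-dibenzyloxybenzoyl)-5-benzyloxy-3-methoxyphenyl]acetate | COC(=O)Cc1cc(OCc2ccccc2)cc(OC)c1C(=O)c1ccc(OCc2ccccc2)cc1OCc1ccccc1
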